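Per hour, a pseudo-first-order flask turns a fixed share of what substrate is left, so the exposure X, the logarithm of substrate charged over substrate left, should climb in a straight line with time.

in all of them: left-handed substrate 20 mM; right-handed substrate 20 mM; free catalyst 0.25 mol%; racemization catalyst 0.21 mol%; impurity 23 µM
- epsilon: partner 4 equiv; the very flask that is asked about, followed so far
- flask: partner 4.00 equiv; time 25 h

epsilon run (percent of the left-handed substrate and right-handed substrate together charged)

| time / h | left-handed product / % | right-handed product / % |
|---|---|---|
| 0.833 | 7.1 | 2.6 |
| 1.33 | 10.4 | 4.4 |
| 2.00 | 14.0 | 6.0 |
| 3.00 | 19.5 | 8.2 |
| 4.00 | 22.3 | 10.3 |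
| 6.00 | 28.2 | 12.8 |
| 10.0 | 35.2 | 15.9 |

(standard deviation of a reading: 0.5 percentage points)

- left-handed product and right-handed product together, in percent of the left-handed substrate and right-handed substrate charged together, at 25 h
- excess of left-handed product over right-handed product in the product at 25 h
- whether the exchange between left-handed substrate and right-handed substrate keeps pace with the reaction: how far the product's excess at 25 h gets from its value without exchange to its value with instant exchange (above 80% keeps pace, below 20% hardly takes part, else lags behind)

- free catalyst is single-handed; left-handed substrate and right-handed substrate are mirror images of each other, charged as a racemate, each of them at the stated concentration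
- on the list of suspects stand: partner -> decomposed reagent; left-handed substrate + racemization catalyst <-> right-handed substrate + racemization catalyst; racemization catalyst + impurity -> spent catalyst; partner <-> dormant form; partner + free catalyst + left-handed substrate -> free catalyst + left-handed product; partner + free catalyst + right-handed substrate -> free catalyst + right-handed product
- an excess is below zero if the other one leads

I take both substrates and both products together. The run so far gives X = 0.223 at 2.00 h, 0.395 at 4.00 h and 0.715 at 10.0 h. The readings already bend away from the straight line: X4/X2 reads 1.77, less than the 2 the line requires. The suspects include losses of partner, so I let the pace fade exponentially with a decay time τ, and X then rises towards a ceiling.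

That ratio gives a first τ of 7.58 h, and the 10.0 h reading then puts the ceiling at 0.976. Going round once more, the 4.00 h reading against that ceiling gives τ = 7.73 h and a ceiling of 0.986. My estimate of the exposure at 25 h is therefore 0.947, which means a yield of 61.2%, and this estimate carries the scatter of the readings.

For the excess, the first reading puts the selectivity factor s, read as the ratio of the two products, at 2.73, so instant exchange would give (s−1)/(s+1) = 46.4% on this reading. The last reading stands at 37.8%, less than that. The impurity charged matches 54.8% of the racemization catalyst. I expect an excess near that last reading and an exchange that lags behind.

The forecast says a yield of 61.5%, an excess of 37.5% and an exchange that lags behind, and its ground for the yield begins with “The rate constants fall steadily”.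

The flask gives 65.3% with an excess of 39.3%, and the exchange lags behind, getting 61% of the way.

    partner → decomposed reagent (k = 0.0660 h⁻¹)
    left-handed substrate + racemization catalyst ⇌ right-handed substrate + racemization catalyst, rate k2*[racemization catalyst]*[left-handed substrate] forward; the back reaction follows from the equilibrium constant (k = 5900 M⁻¹ h⁻¹)
    racemization catalyst + impurity → spent catalyst (k = 5.00 × 10⁵ M⁻¹ h⁻¹)
    partner ⇌ dormant form (K = 0.190, k = 0.0280 h⁻¹)
    partner + free catalyst + left-handed substrate → free catalyst + left-handed product (k = 49000 M⁻² h⁻¹)
    partner + free catalyst + right-handed substrate → free catalyst + right-handed product (k = 18000 M⁻² h⁻¹)

The flask's exposure is 1.06, more than my 0.947. A neighbouring flask holds 0.42 mol% of free catalyst instead of 0.25 mol%. If exposure followed the loading, this neighbour would reach 1.78, a yield of 83.1%. The neighbour gives 79.2%, an exposure of 1.57, less than the scaled value.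

The readings were generated by integration with constants of no real substance; noise was put on by code.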